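We decide to reckon north-west by hand and to count its time in half-lives of a link.

| setting | north-west | south-east | west | north-east | south | east |
|---|---|---|---|---|---|---|
| first end groups | 0.30 M | 0.30 M (fed, over 30 h) | 0.30 M | 0.30 M (in portions, 5, over 30 h) | 0.30 M (fed, over 8.0 h) | 0.30 M |
| second end groups | 0.300 M | 0.300 M | 0.300 M (fed, over 30 h) | 0.300 M | 0.300 M | 0.300 M |
| third end groups | 0.300 M | 0.300 M | 0.300 M | 0.300 M | 0.300 M | 0.300 M |
| temperature | 35 °C | 35 °C |  | 35 °C | 35 °C |  |
| time | 40 h | 40 h | 40 h | 40 h | 40 h | 40 h |
| remark | everything together at the start | all else is in the flask from the start; the feed brings no volume worth counting | the addition at 5 °C, then warmed to 35 °C; the feed brings no volume worth counting | first portion at the start, last at 30 h | all else is in the flask from the start; the feed brings no volume worth counting | everything together at the start at 5 °C, warmed to 35 °C at 30 h |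

    second end groups + links → over-reaction product (k1 = 1.0 /M/h, Ea1 = 74.0 kJ/mol)
    first end groups + second end groups ⇌ links (K2 = 24 /M, k2 = 0.96 /M/h, Ea2 = 72.0 kJ/mol, ΔH2 = −48.0 kJ/mol)
    second end groups → decomposed reagent (k3 = 0.0055 /h, Ea3 = 119 kJ/mol)
    second end groups + third end groups → links of the second sort (k4 = 0.70 /M/h, Ea4 = 76.0 kJ/mol)
    (constants at 35 °C)

- the list of constants is for 35 °C, to be carried to other temperatures by the activation energies and enthalpies

- the flask that comes out highest in amount of over-reaction product, in percent of the first end groups charged; "all alike" if 1.5 percentage points covers them all (north-west / south-east / west / north-east / south / east / all alike)
- amount of over-reaction product at the end, in percent of the first end groups charged, north-west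
- amount of over-reaction product at the end, in percent of the first end groups charged, south-east
- amount of over-reaction product at the end, in percent of the first end groups charged, west
- amount of over-reaction product at the end, in percent of the first end groups charged, north-east
- amount of over-reaction product at the end, in percent of the first end groups charged, south
- amount of over-reaction product at the end, in percent of the first end groups charged, east

1. Two clocks. As charged in north-west, first end groups have a forward half-life of 2.4 h and links a half-life against over-reaction of 2.3 h. A link falling apart has a half-life of 17.3 h, longer than either. So we reckon a fast stage, then a slow one.

2. Fast stage. Second end groups are the limiting reagent, 0.300 M against 0.600 M of first and third end groups together, and we let them divide in the ratio of k2[first end groups] to k4[third end groups]. Shared out at the starting rates, they give a first end group 0.578 lifetimes. Steps with constants 0.96 /M/h and 1.0 /M/h are nearly equal, so we treat them as two equal steps in series. This gives [links] = 0.0973 M and [over-reaction product] = 0.0344 M, with [first end groups] = 0.168 M and [third end groups] = 0.197 M.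

3. Slow stage. The run lasts 2.31 half-lives, so we count a loss of 0.0777 M of links. We let a released second end group meet a link or a third end group. With mean [links] of 0.0487 M, the link's share is 0.261. Each such hit costs two links for one product. The total is 16.8% of the first end groups charged, and we stand by that for now.

4. The weak link. Step 3 counted each release as a loss, but at our fast-stage [first end groups] they recapture at 0.161 /h, against 0.186 /h for escape. The escaping share is 0.536. The working half-life of a link, its half-life of falling apart divided by the share of releases that escape recapture, is 32.3 h. The run now lasts 1.24 of these, we count a loss of 0.0560 M of links, and our reckoning for north-west comes to 15.3%.

5. Ranking. West and east have 10.0 h at 35 °C after warming, which is 0.309 of north-west's working half-lives, so we place them below north-west. With a fifth of the first end groups present, as in north-east's first portion, their pull of 0.0576 /h is weaker than the 0.210 /h of third end groups, so we put north-east, and with it south-east and south, below north-west as well.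

The forecast names north-west, with 19.5% for north-west, above our figure, then 8.5% for south-east, 15% for west, 10.5% for north-east, 11.5% for south and 16% for east. Its grounds for the cold flasks: “The cold flasks mostly just postpone the batch-like chemistry until warming and then have less time for that slow release”.

The simulation gives north-west as highest, with 18.4% there, 7.29% in south-east, 15.0% in west, 10.0% in north-east, 11.4% in south and 15.5% in east.

In north-west the comparison is 40 h against the working half-life of 32.3 h. At 40.0 h links stand at 12.7% of the first end groups charged, where our count gave 13.8%, and third end groups take second end groups at 0.56 of the forward rate of first end groups. Our figure for over-reaction product in north-west lies 3 percentage points below the simulated one.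

Take a neighbour, north-west with 0.51 M of first end groups and the other charges and the time held. The same steps give 0.412 lifetimes and a working half-life of 42.3 h, longer than in north-west, and by our count links stand at 14.2% of the first end groups charged at the end. The simulated neighbour holds 12.0% links and 11.4% over-reaction product, both in percent of the first end groups charged.

All constants are made up, and the outcome is calculated.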